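## The problem

Target 24 is a depsidone. A benzoate ring (ring A: C1 carboxyl, C2 aryl ether oxygen, C3 CHO, C4 OH, C5 H, C6 CH3) is joined twice to the benzene ring of a 2,2-dimethylchroman-4-one (ring B, chromanone numbering O1 to C8a). One link is the diaryl ether from ring A C2 to O7, the other the aryl ester from the C1 carboxyl to O6. Together they close a seven-membered dioxepinone (ring C); the dihydropyranone is ring D.

There is no stereocentre, so the whole difficulty is regiochemical. The ether oxygen sits between two ortho substituents on each ring, which makes Ullmann or SNAr etherification of the two finished rings slow. Ring B has no hydrogen and carries four contiguous oxygens; O6 and O8 are both ortho to O7, so either could close a seven-membered lactone, and the two must be told apart until ring C is closed.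

Several groups limit what can be done late:
- the aryl ester is opened by hydroxide and other nucleophiles;
- the salicylaldehyde is open to oxidants and reductants;
- ring D opens by retro-oxa-Michael reaction in strong base;
- ring A C2 is flanked by two carbonyl groups, so a free O8 phenoxide can attack it (Smiles rearrangement).

The feature that opens a different approach is the pattern of ring A. The C4 hydroxyl is meta to the C2 ether oxygen, the carboxyl at C1 lies next to the C6 methyl, and C5 is unsubstituted. This is exactly what a (2+2)/electrocyclic union of an ester-bearing vinylketene (C4, C1, C6, C5) with an alkynyl ether (C2, C3) writes. The hindered ether oxygen can therefore be carried in on the alkyne instead of being made by aromatic substitution.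

## Retrosynthesis

**24 from 23.** The last bond cut is O8–CH3. O8 has to stay masked until ring C is closed, and a methyl ether is what the oxygen pattern of quinone 1 supplies at this position without extra steps. The forward step must cleave one aryl methyl ether in the presence of an aryl ester, an aldehyde and the tertiary ether of ring D.

**23 from 22.** Ring C is opened at the ester bond between the C1 carboxyl and O6. The neighbouring cut, the diaryl ether, would mean an intramolecular etherification of a depside at two hindered carbons. Lactonisation of a diaryl ether hydroxy acid is the established depsidone closure and leaves the ether to be solved earlier. Seco acid 22 must present only one reachable hydroxyl (O6) to the activated acid.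

**22 from 21, 20 and 19.** Acid, O6 hydroxyl and aldehyde are traced back to a tert-butyl ester, a MOM ether and a silyloxymethyl group. The formyl group is not carried through the ring-forming step, because an alkynyl ether bearing an aldehyde would be a push–pull acceptor and not a ketenophile. The aldehyde is made (19 to 20 to 21) while ester and O6 are still protected, so that MnO2 never meets a free acid or an oxidisable ring B phenol. One acid treatment then frees both partners of the lactonisation (21 to 22).

**19 from 11 and 15 (key disconnection).** Ring A is cut at C3–C4, C1–C2 and C4–C5. This gives alkynyl ether 11, which holds ring B, ring D and the future ether oxygen, and the five-carbon diazo ketoester 15. Against a C2–O disconnection (SNAr or Ullmann between two di-ortho-substituted partners), this cut never forms the hindered C–O bond at an aromatic carbon. Ring A shrinks to a compound made in two steps. The forward reaction needs three things: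
- Wolff migration of the isopropenyl group;
- (2+2) addition in the sense set by the polarisation of the ynol ether;
- no diversion of the ester-bearing ketene through its carbonyl oxygen.

**11 from 7 and 9; 9 from 8.** The O7–C(sp) bond is cut to phenol 7 and dibromoalkene 9, itself one step from aldehyde 8. Copper-catalysed coupling followed by elimination is preferred to the dichlorovinyl ether/alkyllithium route, because the latter cannot be run with the C4 ketone in place.

**7 from 6 and 5.** The three ring B oxygens are differentiated here. O6 is the only free phenol of 5 and takes the MOM group. Of the two methyl ethers of 6, only O7 is para to the C4 ketone, so a nucleophilic demethylation should choose it and leave O8–CH3 as the late protecting group.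

**5 from 3, 2 and 1.** Ring D is cut at O1–C2 and C2–C3 (Kabbe condensation of acetophenone 3 with acetone). The acetyl group is placed at the one free position of hydroquinone 2, the reduced form of quinone 1. Direct use of 3-methylbut-2-enoic acid in protic acid was set aside: electron-rich hydroquinones are alkylated at its β-carbon and lactonise to 4,4-dimethyldihydrocoumarins. Acylation first makes the chroman-4-one unambiguous.

**15 from 14, 12 and 13.** The diazo group goes back to active methylene compound 14, and 14 to a crossed Claisen acylation of tert-butyl acetate 12 with methacryloyl chloride 13. The tert-butyl ester is chosen so that the C1 carboxyl is released by acid together with O6.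

## Roads not taken

**Alternative 1:** Oxidative para-lactonisation.
- Cut: the bond between the ester oxygen and ring B C6.
- Forward step: diaryl ether acid A1, whose ring B is a mono-arylated 2-methoxy-5-methylresorcinol, is oxidised with PhI(OAc)2. The carboxylate adds para to the free phenol, and rearomatisation gives depsidone A2, which lacks ring D.
- Merits: ring B starts from a symmetric resorcinol, so its arylation needs no regiocontrol. O6 is created in the ring closure, so the O6/O8 problem and the selective demethylation of the chosen route disappear. In protecting-group economy on ring B this road is better.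
- Weak points: A1 still needs the hindered diaryl ether made by substitution. The carboxylate can reach two carbons ortho to the ether oxygen (the para C–H and the methoxy-bearing carbon ortho to the phenol), so the site of attack is not secured. A2 is a para-acyloxyphenol and can be oxidised further. Ring D must then be built on A2 by acylation in strong acid beside lactone and aldehyde, and two methyl ethers remain to be cleaved.
- Comparison: the chosen plan has ring D in place from step 3, and no oxidant or strong acid touches the finished depsidone.

**Alternative 2:** Siloxyfuran–ynone cycloaddition.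
- Cut: ring B bonds C5–C6 and C4a–C8a, and O1–C2.
- Forward step: siloxyfuran A3 (silyl group taken as tert-butyldimethylsilyl) adds to ynone A4. The oxygen bridge opens to the arene, and fluoride work-up closes ring D to give chromanone A5.
- Merits: the three ring B oxygens are differentiated by construction (benzyl on O7, free O6, methyl on O8). In regiochemical certainty at O7 this is better than a selective demethylation. A5 would enter the chosen route after MOM protection and hydrogenolysis, giving 7.
- Weak points: it is a ring B synthesis only. Ring A, the hindered ether and the lactone are untouched. A3 is a hydrolytically labile tri-oxygenated furan that needs several steps of its own.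
- Comparison: the chosen plan reaches 7 in five steps from a cheap quinone by standard reactions, and spends its one untested step on joining the rings.

**Alternative 3:** Hexadehydro-Diels–Alder aryne.
- Cut: ring A bonds C1–C2 and C5–C6, with C3–CHO and C4–OH from aryne trapping.
- Forward step: triyne A6 (but-2-ynoate on O6, buta-1,3-diynyl ether on O7) is heated. Ring A and ring C form together, and DMF adds across the C3–C4 aryne to give, after hydrolysis, A7, which is the same compound as 23.
- Merits: the most convergent road. One operation delivers what steps 10 to 14 of the chosen route deliver, and in step count after fragment assembly it is clearly better.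
- Weak points: the tether between diyne and diynophile has five atoms and closes a seven-membered ring, outside the usual three-atom tethers. The aryl ester prefers the conformation that turns the butynoyl group away from the diyne. A terminal buta-1,3-diynyl aryl ether is an unstable, unprecedented precursor. Ring B needs the same O6/O7/O8 differentiation as in the chosen plan.
- Comparison: each pericyclic event of the chosen key step has intermolecular precedent, and both of its precursors are isolable compounds.

Key step: step 10

Remark on the chemistry: the target has no stereocentre, so the only descriptors in the route are the alkene geometries of the non-isolated intermediates 10 and 18; cyclobutenone 17 is racemic and its stereocentre is lost again.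

## Steps

Step 1
Reactants: 1 2,3-dimethoxy-5-methyl-1,4-benzoquinone
Product: 2 2,3-dimethoxy-5-methylbenzene-1,4-diol
Conditions: Na2S2O4, Et2O/H2O, rt, under argon
Reagents that add atoms: none
Why: Dithionite reduction of a 1,4-benzoquinone to its hydroquinone; 2 reoxidises in air and is used at once.

Step 2
Reactants: 2 2,3-dimethoxy-5-methylbenzene-1,4-diol
Product: 3 1-(2,5-dihydroxy-3,4-dimethoxy-6-methylphenyl)ethan-1-one
Conditions: AcOH, BF3·OEt2, 90 °C; then H2O
Reagents that add atoms: acetic acid, CC(=O)O
Why: Friedel–Crafts acetylation (O-acetate and Fries shift) at the only free ring position of an electron-rich hydroquinone; putting the acyl carbon in first rules out conjugate alkylation of the arene, which with 3-methylbut-2-enoic acid leads to dihydrocoumarins.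

Step 3
Reactants: 3 1-(2,5-dihydroxy-3,4-dimethoxy-6-methylphenyl)ethan-1-one
Product: 5 6-hydroxy-7,8-dimethoxy-2,2,5-trimethylchroman-4-one, via enone 4 (not isolated)
Conditions: acetone, pyrrolidine, MeOH, reflux, under argon
Reagents that add atoms: acetone, CC(C)=O
Why: Kabbe condensation: amine-mediated aldol condensation with acetone gives enone 4, and the only hydroxyl ortho to the acyl group closes ring D by oxa-Michael addition (six-membered ring); C2 carries two methyl groups, so no stereocentre arises.

Step 4
Reactants: 5 6-hydroxy-7,8-dimethoxy-2,2,5-trimethylchroman-4-one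
Product: 6 7,8-dimethoxy-6-(methoxymethoxy)-2,2,5-trimethylchroman-4-one
Conditions: MOMCl, iPr2NEt, CH2Cl2, 0 °C to rt
Reagents that add atoms: chloromethyl methyl ether, COCCl
Why: O-alkylation of the single free phenol; the MOM acetal survives thiolate, base, copper catalysis, ketene and fluoride and leaves with acid together with the tert-butyl ester.

Step 5
Reactants: 6 7,8-dimethoxy-6-(methoxymethoxy)-2,2,5-trimethylchroman-4-one
Product: 7 7-hydroxy-8-methoxy-6-(methoxymethoxy)-2,2,5-trimethylchroman-4-one
Conditions: NaSEt, DMF, 100 °C; then aq. NH4Cl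
Reagents that add atoms: none
Why: SN2 demethylation by thiolate: only the O7 phenoxide is stabilised as a vinylogous carboxylate by the para C4 ketone, the known preference for the methoxy group para to an acyl group, whereas O8 is meta; the MOM acetal is inert to thiolate.

Step 6
Reactants: 8 (tert-butyldimethylsilyloxy)acetaldehyde
Product: 9 tert-butyl[(3,3-dibromoprop-2-en-1-yl)oxy]dimethylsilane
Conditions: CBr4, PPh3, Zn dust, CH2Cl2, rt
Reagents that add atoms: carbon tetrabromide, BrC(Br)(Br)Br
Why: Ramirez (Corey–Fuchs) dibromo-olefination; the zinc variant needs one equivalent of phosphine and keeps the medium free of acid for the silyl ether.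

Step 7
Reactants: 7 7-hydroxy-8-methoxy-6-(methoxymethoxy)-2,2,5-trimethylchroman-4-one; 9 tert-butyl[(3,3-dibromoprop-2-en-1-yl)oxy]dimethylsilane
Product: 11 7-{[3-(tert-butyldimethylsilyloxy)prop-1-yn-1-yl]oxy}-8-methoxy-6-(methoxymethoxy)-2,2,5-trimethylchroman-4-one, via bromo enol ether 10 (not isolated)
Conditions: CuI (10 mol %), 2,2′-bipyridine, K3PO4, toluene, 110 °C; then KOtBu, 1,4-dioxane, rt
Reagents that add atoms: none
Why: Copper-catalysed Ullmann-type coupling of a phenol with a 1,1-dibromoalkene at the bromine trans to the substituent gives (Z)-bromo enol ether 10, whose anti H and Br are eliminated by KOtBu to the ynol ether; the C–O bond forms at an unhindered sp2 carbon, which is why a 2,6-disubstituted phenol should be accepted.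

Step 8
Reactants: 12 tert-butyl acetate; 13 methacryloyl chloride
Product: 14 tert-butyl 4-methyl-3-oxopent-4-enoate
Conditions: LiN(iPr)2 (2 equiv), 12 (2 equiv), THF, −78 °C; then 13; aq. NH4Cl
Reagents that add atoms: none
Why: Crossed Claisen acylation of the lithium enolate of 12 by an acid chloride; the second equivalent of enolate deprotonates the product, and at −78 °C attack at the acyl chloride outruns 1,4-addition to the methacryloyl unit.

Step 9
Reactants: 14 tert-butyl 4-methyl-3-oxopent-4-enoate
Product: 15 tert-butyl 2-diazo-4-methyl-3-oxopent-4-enoate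
Conditions: 4-AcNHC6H4SO2N3, Et3N, MeCN, 0 °C to rt
Reagents that add atoms: 4-acetamidobenzenesulfonyl azide, CC(=O)Nc1ccc(cc1)S(=O)(=O)N=[N+]=[N-]
Why: Regitz diazo transfer to an active methylene compound; once the diazo group is in place the compound can no longer enolise, which stops Michael self-condensation of the vinyl ketone.

Step 10
Reactants: 11 7-{[3-(tert-butyldimethylsilyloxy)prop-1-yn-1-yl]oxy}-8-methoxy-6-(methoxymethoxy)-2,2,5-trimethylchroman-4-one; 15 tert-butyl 2-diazo-4-methyl-3-oxopent-4-enoate
Product: 19 tert-butyl 3-[(tert-butyldimethylsilyloxy)methyl]-4-hydroxy-2-{[8-methoxy-6-(methoxymethoxy)-2,2,5-trimethyl-4-oxochroman-7-yl]oxy}-6-methylbenzoate, via vinylketene 16 (not isolated), via vinylcyclobutenone 17 (not isolated), via dienylketene 18 (not isolated)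
Conditions: 15 (1.5 equiv), hν (365 nm), ClCH2CH2Cl, 20 °C; then 80 °C in the dark
Reagents that add atoms: none
Why: Proposed new method: irradiation of 15 expels N2 and the isopropenyl group migrates (Wolff rearrangement) to ester-bearing vinylketene 16, whose carbonyl carbon is attacked by the nucleophilic β-carbon of ynol ether 11 in a (2+2) cycloaddition to cyclobutenone 17; the closest known reaction type is the benzannulation of vinylketenes generated photochemically from α-diazo enones with alkoxy- and siloxyalkynes, and what is untested is the ester on the ketene paired with an aryl ynol ether. Heating in the dark opens 17 by four-electron electrocyclic cleavage to dienylketene 18, which closes ring A by a thermal six-electron disrotatory electrocyclisation between the ketene carbon (C4) and the isopropenyl CH2 (C5), and the cyclohexadienone tautomerises to phenol 19. No stereocentre is set, since the quaternary carbon of 17 becomes C1 of the arene. Regiochemistry rests on the polarisation of 11: its oxygen-bearing carbon bonds to the ester-bearing ketene carbon, so OAr ends at C2 beside the C1 ester and CH2OTBS at C3 beside the new hydroxyl. The Wolff step needs alkenyl migration in preference to alkoxy migration, the normal order for 2-diazo-3-oxo esters. The chemoselectivity needed is (2+2) addition at the ketene C=C and not closure through the ester oxygen; an ester carbonyl is a poor heterodiene terminus, and ring opening of 17 is reversible while only the isomer with the isopropenyl group cis to the ketene can aromatise, so 19 is the thermodynamic sink. Light of 365 nm addresses the diazo n–π* band beside the aryl ketone of 11, and the thermal stage is started only after 15 is consumed so that the new phenol does not meet ketene.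

Step 11
Reactants: 19 tert-butyl 3-[(tert-butyldimethylsilyloxy)methyl]-4-hydroxy-2-{[8-methoxy-6-(methoxymethoxy)-2,2,5-trimethyl-4-oxochroman-7-yl]oxy}-6-methylbenzoate
Product: 20 tert-butyl 4-hydroxy-3-(hydroxymethyl)-2-{[8-methoxy-6-(methoxymethoxy)-2,2,5-trimethyl-4-oxochroman-7-yl]oxy}-6-methylbenzoate
Conditions: Bu4NF, AcOH, THF, 0 °C to rt
Reagents that add atoms: none
Why: Fluoride cleavage of a primary silyl ether; acetic acid keeps the phenoxide concentration low, and tert-butyl ester and MOM acetal are untouched.

Step 12
Reactants: 20 tert-butyl 4-hydroxy-3-(hydroxymethyl)-2-{[8-methoxy-6-(methoxymethoxy)-2,2,5-trimethyl-4-oxochroman-7-yl]oxy}-6-methylbenzoate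
Product: 21 tert-butyl 3-formyl-4-hydroxy-2-{[8-methoxy-6-(methoxymethoxy)-2,2,5-trimethyl-4-oxochroman-7-yl]oxy}-6-methylbenzoate
Conditions: MnO2, CH2Cl2, rt
Reagents that add atoms: none
Why: MnO2 oxidation of an ortho-hydroxybenzyl alcohol to the salicylaldehyde, which is stabilised by the hydrogen bond to the C4 hydroxyl; ring B has no free phenol and the acid is still an ester, so nothing else is oxidisable.

Step 13
Reactants: 21 tert-butyl 3-formyl-4-hydroxy-2-{[8-methoxy-6-(methoxymethoxy)-2,2,5-trimethyl-4-oxochroman-7-yl]oxy}-6-methylbenzoate
Product: 22 3-formyl-4-hydroxy-2-[(6-hydroxy-8-methoxy-2,2,5-trimethyl-4-oxochroman-7-yl)oxy]-6-methylbenzoic acid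
Conditions: CF3CO2H, CH2Cl2, H2O (trace), 0 °C to rt
Reagents that add atoms: none
Why: Acidolysis of the tert-butyl ester (loss of isobutene) and hydrolysis of the MOM acetal in one operation; methyl ether, aldehyde, diaryl ether and ring D are stable to trifluoroacetic acid, so the acid and O6 are freed together and O8 stays masked.

Step 14
Reactants: 22 3-formyl-4-hydroxy-2-[(6-hydroxy-8-methoxy-2,2,5-trimethyl-4-oxochroman-7-yl)oxy]-6-methylbenzoic acid
Product: 23 O8-methyl ether of the target (depsidone 24 with OCH3 in place of OH at chromanone C8)
Conditions: DCC, DMAP (cat.), CH2Cl2 (0.005 M), rt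
Reagents that add atoms: none
Why: Carbodiimide lactonisation as used for depsidone ring closure: O6 is the only hydroxyl within reach of the activated C1 carboxyl, because O8 is methylated and the C4 hydroxyl is para to the carboxyl and hydrogen-bonded to the aldehyde; the ortho-phenylene ether holds the two ends close for the seven-membered ring.

Step 15
Reactants: 23 O8-methyl ether of the target
Product: 24 CNP0271978.0 (target depsidone)
Conditions: BBr3, CH2Cl2, −78 to 0 °C; then H2O
Reagents that add atoms: none
Why: Lewis-acid cleavage of an aryl methyl ether; O8 lies between two ether oxygens that help to bind boron, aryl ester and aldehyde are of the kind carried through boron trihalide demethylations of depsidones, and an acid-induced opening of ring D at the tertiary ether would revert by oxa-Michael closure.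

## Compound list

1 | 2,3-dimethoxy-5-methyl-1,4-benzoquinone | CC1=CC(=O)C(OC)=C(OC)C1=O | starting material
2 | 2,3-dimethoxy-5-methylbenzene-1,4-diol | Cc1cc(O)c(OC)c(OC)c1O | intermediate
3 | 1-(2,5-dihydroxy-3,4-dimethoxy-6-methylphenyl)ethan-1-one | CC(=O)c1c(C)c(O)c(OC)c(OC)c1O | intermediate
4 | 1-(2,5-dihydroxy-3,4-dimethoxy-6-methylphenyl)-3-methylbut-2-en-1-one | CC(C)=CC(=O)c1c(C)c(O)c(OC)c(OC)c1O | intermediate (not isolated)
5 | 6-hydroxy-7,8-dimethoxy-2,2,5-trimethylchroman-4-one | Cc1c(O)c(OC)c(OC)c2OC(C)(C)CC(=O)c12 | intermediate
6 | 7,8-dimethoxy-6-(methoxymethoxy)-2,2,5-trimethylchroman-4-one | Cc1c(OCOC)c(OC)c(OC)c2OC(C)(C)CC(=O)c12 | intermediate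
7 | 7-hydroxy-8-methoxy-6-(methoxymethoxy)-2,2,5-trimethylchroman-4-one | Cc1c(OCOC)c(O)c(OC)c2OC(C)(C)CC(=O)c12 | intermediate
8 | (tert-butyldimethylsilyloxy)acetaldehyde | O=CCO[Si](C)(C)C(C)(C)C | starting material
9 | tert-butyl[(3,3-dibromoprop-2-en-1-yl)oxy]dimethylsilane | BrC(Br)=CCO[Si](C)(C)C(C)(C)C | intermediate
10 | 7-{[(Z)-1-bromo-3-(tert-butyldimethylsilyloxy)prop-1-en-1-yl]oxy}-8-methoxy-6-(methoxymethoxy)-2,2,5-trimethylchroman-4-one | CC(C)(C)[Si](C)(C)OC/C=C(\Br)Oc1c(OCOC)c(C)c2C(=O)CC(C)(C)Oc2c1OC | intermediate (not isolated)
11 | 7-{[3-(tert-butyldimethylsilyloxy)prop-1-yn-1-yl]oxy}-8-methoxy-6-(methoxymethoxy)-2,2,5-trimethylchroman-4-one | CC(C)(C)[Si](C)(C)OCC#COc1c(OCOC)c(C)c2C(=O)CC(C)(C)Oc2c1OC | intermediate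
12 | tert-butyl acetate | CC(=O)OC(C)(C)C | starting material
13 | methacryloyl chloride | CC(=C)C(Cl)=O | starting material
14 | tert-butyl 4-methyl-3-oxopent-4-enoate | CC(=C)C(=O)CC(=O)OC(C)(C)C | intermediate
15 | tert-butyl 2-diazo-4-methyl-3-oxopent-4-enoate | CC(=C)C(=O)C(=[N+]=[N-])C(=O)OC(C)(C)C | intermediate
16 | tert-butyl 3-methyl-2-(oxomethylidene)but-3-enoate | CC(=C)C(=C=O)C(=O)OC(C)(C)C | intermediate (not isolated)
17 | tert-butyl 3-[(tert-butyldimethylsilyloxy)methyl]-2-{[8-methoxy-6-(methoxymethoxy)-2,2,5-trimethyl-4-oxochroman-7-yl]oxy}-4-oxo-1-(prop-1-en-2-yl)cyclobut-2-ene-1-carboxylate (racemic) | CC(=C)C1(C(=O)OC(C)(C)C)C(=O)C(CO[Si](C)(C)C(C)(C)C)=C1Oc1c(OCOC)c(C)c2C(=O)CC(C)(C)Oc2c1OC | intermediate (not isolated)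
18 | tert-butyl (2Z)-4-[(tert-butyldimethylsilyloxy)methyl]-3-{[8-methoxy-6-(methoxymethoxy)-2,2,5-trimethyl-4-oxochroman-7-yl]oxy}-5-oxo-2-(prop-1-en-2-yl)penta-2,4-dienoate | CC(=C)/C(C(=O)OC(C)(C)C)=C(/Oc1c(OCOC)c(C)c2C(=O)CC(C)(C)Oc2c1OC)C(CO[Si](C)(C)C(C)(C)C)=C=O | intermediate (not isolated)
19 | tert-butyl 3-[(tert-butyldimethylsilyloxy)methyl]-4-hydroxy-2-{[8-methoxy-6-(methoxymethoxy)-2,2,5-trimethyl-4-oxochroman-7-yl]oxy}-6-methylbenzoate | Cc1cc(O)c(CO[Si](C)(C)C(C)(C)C)c(Oc2c(OCOC)c(C)c3C(=O)CC(C)(C)Oc3c2OC)c1C(=O)OC(C)(C)C | intermediate
20 | tert-butyl 4-hydroxy-3-(hydroxymethyl)-2-{[8-methoxy-6-(methoxymethoxy)-2,2,5-trimethyl-4-oxochroman-7-yl]oxy}-6-methylbenzoate | Cc1cc(O)c(CO)c(Oc2c(OCOC)c(C)c3C(=O)CC(C)(C)Oc3c2OC)c1C(=O)OC(C)(C)C | intermediate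
21 | tert-butyl 3-formyl-4-hydroxy-2-{[8-methoxy-6-(methoxymethoxy)-2,2,5-trimethyl-4-oxochroman-7-yl]oxy}-6-methylbenzoate | Cc1cc(O)c(C=O)c(Oc2c(OCOC)c(C)c3C(=O)CC(C)(C)Oc3c2OC)c1C(=O)OC(C)(C)C | intermediate
22 | 3-formyl-4-hydroxy-2-[(6-hydroxy-8-methoxy-2,2,5-trimethyl-4-oxochroman-7-yl)oxy]-6-methylbenzoic acid | Cc1cc(O)c(C=O)c(Oc2c(O)c(C)c3C(=O)CC(C)(C)Oc3c2OC)c1C(=O)O | intermediate
23 | O8-methyl ether of the target depsidone | Cc1cc(O)c(C=O)c2c1C(=O)Oc1c(C)c3c(c(OC)c1O2)OC(C)(C)CC3=O | intermediate
24 | CNP0271978.0 | Cc1cc(O)c(C=O)c2c1C(=O)Oc1c(C)c3c(c(O)c1O2)OC(C)(C)CC3=O | target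

## Step count and least certain steps

Total: 15 steps. Longest linear sequence: 12 steps (1 to 5, 7, 10 to 15).

**Step 10 (key step, proposed new method).** Three things may go wrong:
- The ester-bearing ketene may react as an acylketene: stepwise attack of the ynol ether followed by closure through the ester oxygen, or dimerisation before it meets 11.
- The aryl ketone of 11 competes for light and can sensitise the diazo compound to its triplet, which suppresses the Wolff rearrangement.
- Ketene still present during the thermal stage would acylate the new phenol.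

Fallback by known chemistry, from phenol 7 back to seco acid 22: the ether is made by SNAr on a doubly activated fluoroarene.
- Commercial 3-fluoro-5-methylphenol is brominated para to the hydroxyl (NBS, MeCN) to 4-bromo-3-fluoro-5-methylphenol F1.
- F1 is protected (MOMCl, iPr2NEt) as 2-bromo-1-fluoro-5-(methoxymethoxy)-3-methylbenzene F2.
- F2 is lithiated between fluorine and the MOM ether (LiN(iPr)2, THF, −78 °C) and formylated with DMF to 3-bromo-2-fluoro-6-(methoxymethoxy)-4-methylbenzaldehyde F3.
- The aldehyde of F3 is masked in the flask as its lithium α-amino alkoxide (LiN(CH3)CH2CH2N(CH3)2), bromine is exchanged for lithium (n-BuLi, −78 °C) and the aryllithium is trapped with Boc2O, giving tert-butyl 2-fluoro-3-formyl-4-(methoxymethoxy)-6-methylbenzoate F4.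
- Phenol 7 displaces the fluoride of F4, which is flanked by formyl and ester groups (Cs2CO3, DMF, 50 °C), to give tert-butyl 3-formyl-2-{[8-methoxy-6-(methoxymethoxy)-2,2,5-trimethyl-4-oxochroman-7-yl]oxy}-4-(methoxymethoxy)-6-methylbenzoate F5.
- The acid treatment of step 13 removes the tert-butyl ester and both MOM groups of F5 and gives 22.

The price is a tetra-ortho-substituted ether made by substitution and a longer ring A sequence.

**Step 7.** The copper coupling may be slow with a 2,6-dioxygenated phenol and an alkyl-substituted dibromoalkene. In the KOtBu stage the chromanone may enolise and open at ring D, or the ynol ether may isomerise to an allenyl ether.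

Fallback from 7 back to 11: the C–O bond is formed by addition–elimination to trichloroethylene with the ketone temporarily reduced.
- NaBH4 (MeOH, 0 °C) gives racemic 8-methoxy-6-(methoxymethoxy)-2,2,5-trimethylchromane-4,7-diol F6.
- The phenol of F6 reacts with trichloroethylene (K2CO3, DMF, 70 °C) to give racemic 7-{[(E)-1,2-dichloroethenyl]oxy}-8-methoxy-6-(methoxymethoxy)-2,2,5-trimethylchroman-4-ol F7.
- n-BuLi (3.3 equiv, THF, −78 to −40 °C) eliminates HCl and exchanges the remaining chlorine for lithium; paraformaldehyde then gives racemic 7-[(3-hydroxyprop-1-yn-1-yl)oxy]-8-methoxy-6-(methoxymethoxy)-2,2,5-trimethylchroman-4-ol F8.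
- TBSCl and imidazole silylate the primary hydroxyl to give racemic 7-{[3-(tert-butyldimethylsilyloxy)prop-1-yn-1-yl]oxy}-8-methoxy-6-(methoxymethoxy)-2,2,5-trimethylchroman-4-ol F9.
- Dess–Martin periodinane restores the ketone and gives 11.

**Step 5.** Thiolate may attack the O8 methyl as well, or ring D may open by enolisation and the enone may take up thiolate, so regioselectivity or mass balance could be poor.

Fallback from 5 back to 7: the demethylation is directed by the free O6 hydroxyl instead of by the ketone.
- AlCl3 and pyridine (CH2Cl2, reflux) cleave the methoxy group next to the free phenol and give 6,7-dihydroxy-8-methoxy-2,2,5-trimethylchroman-4-one F10.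
- The more acidic O7 hydroxyl, para to the ketone, is allylated (allyl bromide, K2CO3, 1 equiv, DMF) to 7-(allyloxy)-6-hydroxy-8-methoxy-2,2,5-trimethylchroman-4-one F11.
- O6 is protected (MOMCl, iPr2NEt) to give 7-(allyloxy)-8-methoxy-6-(methoxymethoxy)-2,2,5-trimethylchroman-4-one F12.
- Pd(PPh3)4 and morpholine (THF, rt) remove the allyl group and give 7.

**Step 8.** The ester enolate may add 1,4 to the methacryloyl unit, and keto ester 14 may oligomerise by Michael addition on warming or concentration.

Fallback from 12 back to 14: the carbon–carbon bond is made at the aldehyde oxidation level. The lithium enolate of 12 (LiN(iPr)2, THF, −78 °C) adds to methacrolein to give racemic tert-butyl 3-hydroxy-4-methylpent-4-enoate F13, and Dess–Martin periodinane oxidises the allylic alcohol to 14, which is used directly in step 9.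

## Further compounds

F1 | step 10 | 4-bromo-3-fluoro-5-methylphenol | Cc1cc(O)cc(F)c1Br
F2 | step 10 | 2-bromo-1-fluoro-5-(methoxymethoxy)-3-methylbenzene | Cc1cc(OCOC)cc(F)c1Br
F3 | step 10 | 3-bromo-2-fluoro-6-(methoxymethoxy)-4-methylbenzaldehyde | Cc1cc(OCOC)c(C=O)c(F)c1Br
F4 | step 10 | tert-butyl 2-fluoro-3-formyl-4-(methoxymethoxy)-6-methylbenzoate | Cc1cc(OCOC)c(C=O)c(F)c1C(=O)OC(C)(C)C
F5 | step 10 | tert-butyl 3-formyl-2-{[8-methoxy-6-(methoxymethoxy)-2,2,5-trimethyl-4-oxochroman-7-yl]oxy}-4-(methoxymethoxy)-6-methylbenzoate | Cc1cc(OCOC)c(C=O)c(Oc2c(OCOC)c(C)c3C(=O)CC(C)(C)Oc3c2OC)c1C(=O)OC(C)(C)C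
F6 | step 7 | 8-methoxy-6-(methoxymethoxy)-2,2,5-trimethylchromane-4,7-diol (racemic) | Cc1c(OCOC)c(O)c(OC)c2OC(C)(C)CC(O)c12
F7 | step 7 | 7-{[(E)-1,2-dichloroethenyl]oxy}-8-methoxy-6-(methoxymethoxy)-2,2,5-trimethylchroman-4-ol (racemic) | Cc1c(OCOC)c(O/C(Cl)=C\Cl)c(OC)c2OC(C)(C)CC(O)c12
F8 | step 7 | 7-[(3-hydroxyprop-1-yn-1-yl)oxy]-8-methoxy-6-(methoxymethoxy)-2,2,5-trimethylchroman-4-ol (racemic) | Cc1c(OCOC)c(OC#CCO)c(OC)c2OC(C)(C)CC(O)c12
F9 | step 7 | 7-{[3-(tert-butyldimethylsilyloxy)prop-1-yn-1-yl]oxy}-8-methoxy-6-(methoxymethoxy)-2,2,5-trimethylchroman-4-ol (racemic) | Cc1c(OCOC)c(OC#CCO[Si](C)(C)C(C)(C)C)c(OC)c2OC(C)(C)CC(O)c12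
F10 | step 5 | 6,7-dihydroxy-8-methoxy-2,2,5-trimethylchroman-4-one | Cc1c(O)c(O)c(OC)c2OC(C)(C)CC(=O)c12
F11 | step 5 | 7-(allyloxy)-6-hydroxy-8-methoxy-2,2,5-trimethylchroman-4-one | Cc1c(O)c(OCC=C)c(OC)c2OC(C)(C)CC(=O)c12
F12 | step 5 | 7-(allyloxy)-8-methoxy-6-(methoxymethoxy)-2,2,5-trimethylchroman-4-one | Cc1c(OCOC)c(OCC=C)c(OC)c2OC(C)(C)CC(=O)c12
F13 | step 8 | tert-butyl 3-hydroxy-4-methylpent-4-enoate (racemic) | CC(=C)C(O)CC(=O)OC(C)(C)C
A1 | alternative 1 | 3-formyl-2-(3-hydroxy-2-methoxy-5-methylphenoxy)-4-methoxy-6-methylbenzoic acid | Cc1cc(O)c(OC)c(Oc2c(C=O)c(OC)cc(C)c2C(=O)O)c1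
A2 | alternative 1 | depsidone without ring D (ring A: 3-formyl, 4-methoxy, 6-methyl; ring B: methyl next to the lactone oxygen, free hydroxyl para to it, methoxy next to the ether oxygen) | Cc1cc(OC)c(C=O)c2c1C(=O)Oc1c(C)cc(O)c(OC)c1O2
A3 | alternative 2 | 4-(benzyloxy)-2-(tert-butyldimethylsilyloxy)-3-methoxyfuran | COc1c(OCc2ccccc2)coc1O[Si](C)(C)C(C)(C)C
A4 | alternative 2 | 6-methylhept-5-en-2-yn-4-one | CC#CC(=O)C=C(C)C
A5 | alternative 2 | 7-(benzyloxy)-6-hydroxy-8-methoxy-2,2,5-trimethylchroman-4-one | Cc1c(O)c(OCc2ccccc2)c(OC)c2c1C(=O)CC(C)(C)O2
A6 | alternative 3 | 7-(buta-1,3-diyn-1-yloxy)-8-methoxy-2,2,5-trimethyl-4-oxochroman-6-yl but-2-ynoate | CC#CC(=O)Oc1c(C)c2C(=O)CC(C)(C)Oc2c(OC)c1OC#CC#C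
A7 | alternative 3 | O8-methyl ether of the target depsidone (same compound as 23) | Cc1cc(O)c(C=O)c2c1C(=O)Oc1c(C)c3c(c(OC)c1O2)OC(C)(C)CC3=O
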